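**Plan**
- Feature: in the cyclohexane ring the trans O4/O5 pair lies next to the C3 carbinol. With C3 as a ketone, C3(=O)–C4(O-acyl)–C5(OH) is an aldol retron, and the other ring atoms C2–C1(C7)–C6 with their two arms are the carbon skeleton of citric acid.
- Cuts (retro): the O5 ester, C3–H (back to the ketone), the ring bond C4–C5 (aldol), then O4–C4 (carboxylate alkylation), C3–C4 (one-carbon homologation) and C1–C6 (enolate allylation).
- Forward: the chain is built on (R)-malic acid (allylation at C1, acetonide, bromomethyl ketone, O-benzylvanillate, ozonolysis). The only ring then closes by an (S)-proline aldol, followed by reduction, the second ester and deprotection.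
- The citrate-type unit is taken from malic acid so that C1 is fixed by a stereocontrolled alkylation and not by a desymmetrisation.
- Stereochemistry: C1 from (R)-malic acid by self-regeneration of the stereocentre; C4 and C5 from (S)-proline in the ring closure; C3 from hydride delivery directed by the 5-OH.

Key step: step 8

Remark: the target is taken as 4,5-di-O-vanilloyl-(−)-quinic acid; ring compounds use quinate numbering (C1 carbinol carbon, C7 carboxyl carbon), and salts of numbered compounds and catalyst-bound species are not numbered separately.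

Step 1
Reactants: 1 (R)-malic acid
Product: 2 2-[(2R,4R)-2-tert-butyl-5-oxo-1,3-dioxolan-4-yl]acetic acid
Conditions: t-BuCHO, p-TsOH·H2O (cat.), H2SO4 (cat.), pentane, reflux, Dean–Stark; recrystallisation
Reagents that add atoms: pivalaldehyde, CC(C)(C)C=O
Why: Acid-catalysed acetalisation of the α-hydroxy acid unit with azeotropic removal of water (Seebach dioxolanone formation) should give mainly the 2,4-cis acetal, which is purified by crystallisation, so that the new acetal carbon stores the configuration of malic acid.

Step 2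
Reactants: 2 2-[(2R,4R)-2-tert-butyl-5-oxo-1,3-dioxolan-4-yl]acetic acid; 3 allyl bromide
Product: 4 2-[(2R,4R)-2-tert-butyl-5-oxo-4-(prop-2-en-1-yl)-1,3-dioxolan-4-yl]acetic acid
Conditions: LiHMDS (2.1 equiv), THF, −78 °C; allyl bromide, −78 → −20 °C; aq. HCl
Reagents that add atoms: none
Why: Alkylation with self-regeneration of the stereocentre: the enolate–carboxylate dianion is allylated on the ring face opposite to the tert-butyl group, which creates the quaternary carbon (later C1) with overall retention.

Step 3
Reactants: 4 2-[(2R,4R)-2-tert-butyl-5-oxo-4-(prop-2-en-1-yl)-1,3-dioxolan-4-yl]acetic acid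
Product: 5 (2R)-2-hydroxy-2-(prop-2-en-1-yl)butanedioic acid
Conditions: 2 M KOH, MeOH/H2O, rt; HCl to pH 1, EtOAc extraction
Reagents that add atoms: potassium hydroxide, [K+].[OH-]
Why: Saponification of the acylal-type lactone releases pivalaldehyde and the hydroxy diacid, and the quaternary stereocentre cannot epimerise.

Step 4
Reactants: 5 (2R)-2-hydroxy-2-(prop-2-en-1-yl)butanedioic acid
Product: 6 2-[(4R)-2,2-dimethyl-5-oxo-4-(prop-2-en-1-yl)-1,3-dioxolan-4-yl]acetic acid
Conditions: Me2C(OMe)2, p-TsOH (cat.), rt
Reagents that add atoms: 2,2-dimethoxypropane, COC(C)(C)OC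
Why: Acid-catalysed transketalisation closes the five-membered dioxolanone on the α-hydroxy acid unit in preference to a six-membered ring with the other carboxyl group, as with malic acid itself, and gives a 1,7-protecting group that dilute acid removes at the end.

Step 5
Reactants: 6 2-[(4R)-2,2-dimethyl-5-oxo-4-(prop-2-en-1-yl)-1,3-dioxolan-4-yl]acetic acid; 7 (trimethylsilyl)diazomethane
Product: 10 (5R)-5-(3-bromo-2-oxopropyl)-2,2-dimethyl-5-(prop-2-en-1-yl)-1,3-dioxolan-4-one, via acid chloride 8 (not isolated), via diazoketone 9 (not isolated)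
Conditions: (COCl)2, DMF (cat.), CH2Cl2, 0 °C → rt; TMSCHN2 (1.5 equiv), THF/MeCN, 0 °C; 48% aq. HBr, 0 °C
Reagents that add atoms: hydrogen bromide, Br
Why: Acylation of the diazoalkane by the acid chloride (first stage of an Arndt–Eistert sequence, the chloride ion taking off the silyl group) and hydrobromination of the diazoketone should give the bromomethyl ketone without any metal carbenoid that could cyclopropanate the allyl group.

Step 6
Reactants: 10 (5R)-5-(3-bromo-2-oxopropyl)-2,2-dimethyl-5-(prop-2-en-1-yl)-1,3-dioxolan-4-one; 11 4-(benzyloxy)-3-methoxybenzoic acid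
Product: 12 3-[(4R)-2,2-dimethyl-5-oxo-4-(prop-2-en-1-yl)-1,3-dioxolan-4-yl]-2-oxopropyl 4-(benzyloxy)-3-methoxybenzoate
Conditions: KHCO3, DMF, rt
Reagents that add atoms: none
Why: SN2 O-alkylation of the potassium carboxylate by the activated α-bromo ketone (phenacyl ester formation) places the first vanilloyl unit on the oxygen that becomes O4.

Step 7
Reactants: 12 3-[(4R)-2,2-dimethyl-5-oxo-4-(prop-2-en-1-yl)-1,3-dioxolan-4-yl]-2-oxopropyl 4-(benzyloxy)-3-methoxybenzoate
Product: 14 3-[(4R)-2,2-dimethyl-5-oxo-4-(2-oxoethyl)-1,3-dioxolan-4-yl]-2-oxopropyl 4-(benzyloxy)-3-methoxybenzoate, via ozonide 13 (not isolated)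
Conditions: O3, CH2Cl2, −78 °C (Sudan Red 7B end point); PPh3, −78 °C → rt
Reagents that add atoms: ozone, [O-][O+]=O
Why: Ozonolysis with reductive work-up cleaves the monosubstituted alkene, which reacts much faster than the ester-deactivated aryl ethers when the end point is shown by an indicator dye; the stereocentre of the ozonide is lost again.

Step 8
Reactants: 14 3-[(4R)-2,2-dimethyl-5-oxo-4-(2-oxoethyl)-1,3-dioxolan-4-yl]-2-oxopropyl 4-(benzyloxy)-3-methoxybenzoate
Product: 15 4-O-[4-(benzyloxy)-3-methoxybenzoyl]-3-dehydroquinic acid 1,7-acetonide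
Conditions: (S)-proline (30 mol%), DMSO (0.05 M), rt
Reagents that add atoms: none
Why: (S)-Proline condenses with the C3 ketone, and of the possible enamines only the one toward the acyloxy-bearing C4 can cyclise, since the enamines at C2 or C6 could only close four-membered rings and revert; this enamine adds through C4 to the C5 aldehyde while the carboxylic acid of the catalyst protonates the aldehyde oxygen (Houk–List transition state). The closest known reactions are the Hajos–Parrish cyclisation and the proline aldol of hydroxyacetone, an α-oxygenated ketone donor. The cyclohexane ring closes in the 6-(enolendo)-exo-trig mode through a chair in which the C4–O bond and the aldehyde oxygen are both axial and anti to each other. C4 is set by the enamine geometry (acyloxy group trans to nitrogen) together with attack on the enamine face that carries the carboxyl group of the (S)-catalyst, and C5 by the hydrogen bond that turns the aldehyde oxygen toward that carboxyl group, so the two oxygens should end up trans and, after ring inversion, diequatorial with O5 cis to C7. The step needs catalyst control of the absolute configuration against the resident C1 centre and freedom from retro-aldol and β-elimination at C1: in the required chair the developing alkoxide lies over the lactone carbonyl carbon and not over the acetal oxygen, and O1 is held in the acetonide, which excludes retro-aldol cleavage and offers only a poor leaving group. High dilution is used to suppress intermolecular aldolisation through the aldehyde enamine.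

Step 9
Reactants: 15 4-O-[4-(benzyloxy)-3-methoxybenzoyl]-3-dehydroquinic acid 1,7-acetonide
Product: 16 4-O-[4-(benzyloxy)-3-methoxybenzoyl]quinic acid 1,7-acetonide
Conditions: Me4NBH(OAc)3, MeCN/AcOH (1:1), −30 → −20 °C; aq. Rochelle salt
Reagents that add atoms: none
Why: Hydroxyl-directed reduction with triacetoxyborohydride (Evans–Saksena): the reagent binds to O5 and delivers hydride intramolecularly to give the 3,5-anti diol with the axial 3-OH cis to O4, external attack anti to the axial C1–O bond would give the same epimer, and the acidic medium holds back acyl migration and β-elimination.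

Step 10
Reactants: 11 4-(benzyloxy)-3-methoxybenzoic acid
Product: 17 4-(benzyloxy)-3-methoxybenzoyl chloride
Conditions: (COCl)2, DMF (cat.), CH2Cl2, rt; evaporation
Reagents that add atoms: oxalyl chloride, ClC(=O)C(=O)Cl
Why: Standard conversion of a carboxylic acid into its chloride with oxalyl chloride under DMF catalysis (Vilsmeier-type activation), which the ethers tolerate.

Step 11
Reactants: 16 4-O-[4-(benzyloxy)-3-methoxybenzoyl]quinic acid 1,7-acetonide; 17 4-(benzyloxy)-3-methoxybenzoyl chloride
Product: 18 4,5-bis-O-[4-(benzyloxy)-3-methoxybenzoyl]quinic acid 1,7-acetonide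
Conditions: pyridine, DMAP (cat.), CH2Cl2, −20 → 0 °C
Reagents that add atoms: none
Why: DMAP-catalysed acylation should take the equatorial 5-OH in preference to the axial 3-OH, which is 1,3-diaxial to O1 and flanked by the 4-ester, and 5-O-acylation next to a 1,7-acetonide is known for quinic acid.

Step 12
Reactants: 18 4,5-bis-O-[4-(benzyloxy)-3-methoxybenzoyl]quinic acid 1,7-acetonide
Product: 19 4,5-di-O-vanilloylquinic acid 1,7-acetonide
Conditions: H2 (1 atm), 10% Pd/C, EtOAc, rt
Reagents that add atoms: none
Why: Catalytic hydrogenolysis cleaves the two aryl benzyl ethers under neutral conditions and leaves the benzoate-type esters and the acetonide untouched.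

Step 13
Reactants: 19 4,5-di-O-vanilloylquinic acid 1,7-acetonide
Product: 20 burkinabin C (4,5-di-O-vanilloyl-(−)-quinic acid)
Conditions: 1 M aq. HCl/THF (1:3), rt; lyophilisation, RP-C18
Reagents that add atoms: water, O
Why: Acid-catalysed hydrolysis of the dioxolanone ketal at room temperature frees the tertiary hydroxyl and the carboxyl group, acyl migration in quinic acid esters is slow in acid, and no lactone can form because the free 3-OH is trans to the carboxyl group.

**Compound list**

1 | (R)-malic acid | O[C@H](CC(=O)O)C(=O)O | starting material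
2 | 2-[(2R,4R)-2-tert-butyl-5-oxo-1,3-dioxolan-4-yl]acetic acid (tert-butyl cis to the CH2CO2H arm) | CC(C)(C)[C@@H]1O[C@H](CC(=O)O)C(=O)O1 | intermediate
3 | allyl bromide | C=CCBr | starting material
4 | 2-[(2R,4R)-2-tert-butyl-5-oxo-4-(prop-2-en-1-yl)-1,3-dioxolan-4-yl]acetic acid (allyl trans to tert-butyl) | CC(C)(C)[C@@H]1O[C@](CC=C)(CC(=O)O)C(=O)O1 | intermediate
5 | (2R)-2-hydroxy-2-(prop-2-en-1-yl)butanedioic acid | O[C@](CC=C)(CC(=O)O)C(=O)O | intermediate
6 | 2-[(4R)-2,2-dimethyl-5-oxo-4-(prop-2-en-1-yl)-1,3-dioxolan-4-yl]acetic acid | CC1(C)O[C@](CC=C)(CC(=O)O)C(=O)O1 | intermediate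
7 | (trimethylsilyl)diazomethane | C[Si](C)(C)C=[N+]=[N-] | starting material
8 | 2-[(4R)-2,2-dimethyl-5-oxo-4-(prop-2-en-1-yl)-1,3-dioxolan-4-yl]acetyl chloride (formed and used in step 5 without isolation) | CC1(C)O[C@](CC=C)(CC(=O)Cl)C(=O)O1 | intermediate
9 | (5R)-5-(3-diazo-2-oxopropyl)-2,2-dimethyl-5-(prop-2-en-1-yl)-1,3-dioxolan-4-one (formed and used in step 5 without isolation) | CC1(C)O[C@](CC=C)(CC(=O)C=[N+]=[N-])C(=O)O1 | intermediate
10 | (5R)-5-(3-bromo-2-oxopropyl)-2,2-dimethyl-5-(prop-2-en-1-yl)-1,3-dioxolan-4-one | CC1(C)O[C@](CC=C)(CC(=O)CBr)C(=O)O1 | intermediate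
11 | 4-(benzyloxy)-3-methoxybenzoic acid | COc1cc(ccc1OCc1ccccc1)C(=O)O | starting material
12 | 3-[(4R)-2,2-dimethyl-5-oxo-4-(prop-2-en-1-yl)-1,3-dioxolan-4-yl]-2-oxopropyl 4-(benzyloxy)-3-methoxybenzoate | CC1(C)O[C@](CC=C)(CC(=O)COC(=O)c2ccc(OCc3ccccc3)c(OC)c2)C(=O)O1 | intermediate
13 | 3-[(4R)-2,2-dimethyl-5-oxo-4-(1,2,4-trioxolan-3-ylmethyl)-1,3-dioxolan-4-yl]-2-oxopropyl 4-(benzyloxy)-3-methoxybenzoate (ozonide, both epimers at the trioxolane carbon; formed and used in step 7 without isolation) | CC1(C)O[C@](CC2OCOO2)(CC(=O)COC(=O)c2ccc(OCc3ccccc3)c(OC)c2)C(=O)O1 | intermediate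
14 | 3-[(4R)-2,2-dimethyl-5-oxo-4-(2-oxoethyl)-1,3-dioxolan-4-yl]-2-oxopropyl 4-(benzyloxy)-3-methoxybenzoate | CC1(C)O[C@](CC=O)(CC(=O)COC(=O)c2ccc(OCc3ccccc3)c(OC)c2)C(=O)O1 | intermediate
15 | 4-O-[4-(benzyloxy)-3-methoxybenzoyl]-3-dehydroquinic acid 1,7-acetonide (C1 spiro-fused to a 2,2-dimethyl-1,3-dioxolan-4-one; O4 and 5-OH trans; 5-OH cis to C7) | CC1(C)O[C@@]2(C[C@@H](O)[C@H](OC(=O)c3ccc(OCc4ccccc4)c(OC)c3)C(=O)C2)C(=O)O1 | intermediate
16 | 4-O-[4-(benzyloxy)-3-methoxybenzoyl]quinic acid 1,7-acetonide (3-OH cis to O4 and to O1) | CC1(C)O[C@@]2(C[C@@H](O)[C@H](OC(=O)c3ccc(OCc4ccccc4)c(OC)c3)[C@H](O)C2)C(=O)O1 | intermediate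
17 | 4-(benzyloxy)-3-methoxybenzoyl chloride | COc1cc(ccc1OCc1ccccc1)C(=O)Cl | intermediate
18 | 4,5-bis-O-[4-(benzyloxy)-3-methoxybenzoyl]quinic acid 1,7-acetonide | CC1(C)O[C@@]2(C[C@@H](OC(=O)c3ccc(OCc4ccccc4)c(OC)c3)[C@H](OC(=O)c3ccc(OCc4ccccc4)c(OC)c3)[C@H](O)C2)C(=O)O1 | intermediate
19 | 4,5-di-O-vanilloylquinic acid 1,7-acetonide | CC1(C)O[C@@]2(C[C@@H](OC(=O)c3ccc(O)c(OC)c3)[C@H](OC(=O)c3ccc(O)c(OC)c3)[C@H](O)C2)C(=O)O1 | intermediate
20 | burkinabin C, 4,5-di-O-vanilloyl-(−)-quinic acid | COc1cc(C(=O)O[C@@H]2[C@H](O)C[C@@](O)(C(=O)O)C[C@H]2OC(=O)c2ccc(O)c(OC)c2)ccc1O | target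

**Step count and risks**

Total step count: 13. Longest linear sequence: 12 (steps 1–9 and 11–13; step 10 is a one-step branch).

Most likely to fail, in this order:

1. Step 8 (ring closure).
   - What may go wrong: the aldehyde forms its enamine faster than the ketone, which can lead to β-elimination of the C1 acetal oxygen or to intermolecular aldolisation; the resident C1 centre may also erode the facial control of the catalyst.
   - Fallback: the ring would be closed at the same C4–C5 position by olefin metathesis and the two oxygens introduced afterwards. It sets out from acid 6 and comes back at 18.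
   - The chloride 8 of acid 6 (made as in step 5) would be coupled with tributyl(vinyl)stannane (BnPd(PPh3)2Cl cat., Stille acylation) to the vinyl ketone (5R)-2,2-dimethyl-5-(2-oxobut-3-en-1-yl)-5-(prop-2-en-1-yl)-1,3-dioxolan-4-one F1.
   - Ring-closing metathesis (Grubbs II, CH2Cl2, 40 °C) should give the spiro enone (5R)-2,2-dimethyl-1,3-dioxaspiro[4.5]dec-8-ene-4,7-dione F2.
   - Luche reduction, with hydride expected anti to the axial C1–O bond, should give the allylic alcohol 4,5-didehydro-4,5-dideoxyquinic acid 1,7-acetonide F3.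
   - VO(acac)2/t-BuOOH should give the syn epoxy alcohol 4,5-anhydro-5-epi-quinic acid 1,7-acetonide F4.
   - Ti(OiPr)4-mediated opening with acid 11 at C5, the epoxide carbon remote from the hydroxyl, with inversion, should give 5-O-[4-(benzyloxy)-3-methoxybenzoyl]quinic acid 1,7-acetonide F5.
   - Acylation of its equatorial 4-OH with 17 (pyridine, CH2Cl2, −20 °C) would return to the route at 18.

2. Step 11 (second ester).
   - What may go wrong: incomplete discrimination between the equatorial 5-OH and the axial 3-OH, or base-induced migration of the O4 acyl group to O3 before the acylation is complete.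
   - Fallback: it sets out from ketol 15 and comes back at 18, bypassing 16. An Evans–Tishchenko reaction with 4-(benzyloxy)-3-methoxybenzaldehyde (SmI2 15 mol%, premixed with the aldehyde, THF, −10 °C) would transfer the acyl group to O5 through the hemiacetal and deliver its hydride to C3 cis to O5 in one operation.
   - The position of the ester is then fixed by the mechanism and not by a rate difference between two hydroxyls; no new compound is formed (F0).

3. Step 9 (reduction at C3).
   - What may go wrong: hydride delivery to the wrong face of C3 if the diaxial conformer needed for intramolecular transfer is not populated, or acyl migration within the resulting diol monoester.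
   - Fallback: it sets out from 15 and comes back at 18. Ketol 15 would first be acylated with 17 (pyridine, CH2Cl2, −20 °C, no DMAP) to 4,5-bis-O-[4-(benzyloxy)-3-methoxybenzoyl]-3-dehydroquinic acid 1,7-acetonide F6, in which no free hydroxyl is left as a migration terminus.
   - The ketone would then be reduced with NaBH4/CeCl3 (MeOH/THF, −78 °C, AcOH quench) under steric approach control, axial attack being blocked by the axial C1–O bond, to give 18 directly.

**Further compounds**

F1 | step 8 | (5R)-2,2-dimethyl-5-(2-oxobut-3-en-1-yl)-5-(prop-2-en-1-yl)-1,3-dioxolan-4-one | CC1(C)O[C@](CC=C)(CC(=O)C=C)C(=O)O1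
F2 | step 8 | (5R)-2,2-dimethyl-1,3-dioxaspiro[4.5]dec-8-ene-4,7-dione | CC1(C)O[C@@]2(CC=CC(=O)C2)C(=O)O1
F3 | step 8 | 4,5-didehydro-4,5-dideoxyquinic acid 1,7-acetonide (3-OH cis to O1) | CC1(C)O[C@@]2(CC=C[C@H](O)C2)C(=O)O1
F4 | step 8 | 4,5-anhydro-5-epi-quinic acid 1,7-acetonide (epoxide cis to the 3-OH) | CC1(C)O[C@@]2(C[C@@H]3O[C@@H]3[C@H](O)C2)C(=O)O1
F5 | step 8 | 5-O-[4-(benzyloxy)-3-methoxybenzoyl]quinic acid 1,7-acetonide | CC1(C)O[C@@]2(C[C@@H](OC(=O)c3ccc(OCc4ccccc4)c(OC)c3)[C@H](O)[C@H](O)C2)C(=O)O1
F0 | step 11 | none | none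
F6 | step 9 | 4,5-bis-O-[4-(benzyloxy)-3-methoxybenzoyl]-3-dehydroquinic acid 1,7-acetonide | CC1(C)O[C@@]2(C[C@@H](OC(=O)c3ccc(OCc4ccccc4)c(OC)c3)[C@H](OC(=O)c3ccc(OCc4ccccc4)c(OC)c3)C(=O)C2)C(=O)O1
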